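**Assumption (one line):** the core is numbered as a 6H‑isochromene (C1, O2, C3, C4, C4a, C5, C6, C7, C8, C8a), and the SMILES is read as (7R), with C8 ranking above C6 because C8a carries three carbons.

## The problem

- The target is a 6H‑isochromene‑6,8(7H)‑dione. A 4‑alkylidene‑4H‑pyran (O2, C1, C3, C4) is fused through C4a–C8a to a cyclohexenedione (C5–C8), with a heptyl group on C3. No ring is aromatic, but the core is one oxidation level above a 2‑benzopyrylium, which is why it is normally made from an arene.
- The only stereocentre is C7, a quaternary carbinol ester flanked by the C6 and C8 ketones. Nothing else in the molecule can control it, so it must be set absolutely.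
- C7 is stereogenic only because its two carbonyls differ in what lies beyond them (C5–H on one side, C8a=C1 on the other). Any intermediate that lacks C1 and can enolise at C8a has an enolate with a mirror plane through C7 and C4a, and racemises at once. So C1 must be on C8a before the carbocycle closes, or C7 must be made on the finished skeleton.
- The pyran must close through O2–C3 with the heptyl group at C3, not through the five‑membered alternative.
- Sensitive groups: the tertiary α‑ketol ester (acyl shift, retro‑Claisen and deformylation with hydroxide or alkoxide), the electrophilic C1 (amines give vinylogous pyridones) and the acid‑labile enol ether. The decanoate is best put on last.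
- The enabling feature: C7 with its oxygen, its methyl group and C8 is the skeleton of lactic acid, and C6 is an acyl group on the lactate α‑carbon. The remaining atoms C5–C4a(–C4≡C3–heptyl)–C8a–C1 are an alkynyl pentenedial‑type chain whose anion carries carbanion character at C8a. The carbocycle can therefore be closed by acyl substitution at the lactate carboxyl (C8), and the alkyne then takes the formyl oxygen to make the pyran.

## Retrosynthesis

**17 ⇒ 15 + 16.** The ester C–O bond of the decanoate is cut last. This keeps the base‑labile α‑ketol ester out of every carbanion step and leaves a tertiary‑alcohol acylation that is standard for this ring system. The forward step must acylate a hindered carbinol without strong base.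

**15 ⇒ 14.** The O2–C3 bond is cut, turning the pyran into a formyl group on C8a and an alkyne on C4a. The alkyne is preferred to a C3 ketone because it adds no further acidic or electrophilic carbonyl to the chain and is polarised by the C4a=C5–C6=O enone toward attack at C3. The forward step is a 6‑endo‑dig cycloisomerisation, and only the formyl oxygen can reach the alkyne.

**14 ⇒ 13.** The C8–C8a bond is cut, opening the carbocycle to an acyclic keto‑enal in which C8 is the lactone carbonyl of a lactic acid/pivalaldehyde dioxolanone. This cut is preferred to C5–C6 or C4a–C5 because C1 is already on C8a, so no symmetric enolate can form, and because the nucleophile is a stabilised anion formed by simple deprotonation at C5. The precursor has no carbocycle, no pyran and only a removable acetal centre besides C7. The forward reaction must be C‑acylation at C8a with loss of pivalaldehyde.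

**13 ⇒ 12 + 6.** The C5–C6 bond is cut between an acid chloride (C6) and the terminal carbon of a 1‑siloxydiene. The acid chloride is the more reactive of the two acyl carbons on C7, so it reacts first and intermolecularly, and the lactone is left for the ring closure. That order decides which carbonyl becomes C6 and which C8, and hence the configuration of C7. The forward reaction must attack through the diene terminus.

**12 ⇒ 9 ⇒ 7 + 8.** The C6–C7 bond is cut to the enolate of the dioxolanone 9 and CO2. Self‑regeneration of stereocentres puts the new carboxyl where the lactate α‑hydrogen was. With the new carbon as C6 and the lactate carboxyl as C8, (S)‑lactic acid 7 gives (7R).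

**6 ⇒ 5 ⇒ 4 ⇒ 1 + 2.** The siloxydiene comes from the enal 5 by γ‑deprotonation, the enal from the allylic alcohol 4, and 4 from the commercial enynol 1 by alkylation of its acetylide with 1‑iodoheptane 2. No stereochemistry is involved; the alkene geometry is erased in 6.

## Roads not taken

**Alternative 1:** (the obvious route) Cut the C7–O bond on an arene. A Sonogashira‑derived alkynyl resorcinaldehyde A1 is cycloisomerised with Au(OAc)3 to the 2‑benzopyrylium, drawn as its neutral form A2. A2 is then hydroxylated at C7 with dearomatisation to give 15, which is acylated. In A2, C7 is a trigonal carbon of a nearly symmetric 2‑methylresorcinol, so the oxidant must choose a face with no help from the substrate. IBX gives the racemate. A single enantiomer needs a stoichiometric chiral copper–dioxygen–sparteine oxidant or an enzyme. The arene A1 itself needs several regiocontrolled steps. The chosen plan takes C7 from lactic acid and uses no oxidant on the core.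

**Alternative 2:** Cut C5–C6 and C8–C8a together. An Effenberger‑type double acylation of the anhydrobase A3 with the prochiral malonyl dichloride A4, under a chiral Lewis base, would give 17 in one step from two achiral pieces. Two unproven events are coupled. Selection between the enantiotopic COCl groups of a 2,2‑disubstituted malonyl dichloride has no precedent, and any uncatalysed acylation gives racemate. After the first acylation, C8a is the γ‑carbon of a vinylogous ester and a poor nucleophile. The chosen plan keeps the same two disconnections but distinguishes the acyl carbons chemically (acid chloride against lactone) and keeps the pyran open so that C8a is a carbanion.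

**Alternative 3:** Close the carbocycle before C1 is attached. The enolate 10 is acylated with an enynoyl chloride to A5, a vinylogous Dieckmann closure gives the cyclohexenedione A6, and C8a is then formylated and the pyran closed. The enolate of A6 has a mirror plane through C7 and C4a, so the lactic acid configuration is lost as soon as A6 forms. Recovering it would need a catalyst that formylates one of two enantiotopic carbons of a symmetric dienolate, for which no defensible system exists. The chosen plan avoids this by carrying C1 through the ring closure.

Key step: step 7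

## Route

Step 1
Reactants: 1 (2E)-3-methylpent-2-en-4-yn-1-ol; 2 1-iodoheptane
Product: 4 (2E)-3-methyldodec-2-en-4-yn-1-ol, via dilithio alkoxide acetylide 3 (not isolated)
Conditions: n-BuLi (2.1 equiv), THF, −78 → 0 °C; 2, DMPU, 0 °C → rt; H2O
Reagents that add atoms: none
Why: Alkylation of a lithium acetylide by a primary iodide; the alkoxide is a poorer nucleophile in THF/DMPU and no stereocentre is involved (the Z isomer of 1 or the mixture would serve as well).

Step 2
Reactants: 4 (2E)-3-methyldodec-2-en-4-yn-1-ol
Product: 5 (2E)-3-methyldodec-2-en-4-ynal
Conditions: MnO2 (10 equiv), CH2Cl2, rt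
Reagents that add atoms: none
Why: Selective allylic oxidation with MnO2 stops at the aldehyde and leaves the alkyne alone.

Step 3
Reactants: 5 (2E)-3-methyldodec-2-en-4-ynal
Product: 6 tert-butyl(dimethyl){[(1E)-3-methylidenedodec-1-en-4-yn-1-yl]oxy}silane
Conditions: TBSOTf, Et3N, Et2O, 0 °C → rt
Reagents that add atoms: tert-butyldimethylsilyl triflate, CC(C)(C)[Si](C)(C)OS(=O)(=O)C(F)(F)F
Why: Standard silyl dienol ether formation: O‑silylation of the enal and γ‑deprotonation at the only γ‑position (the methyl group) give the 1‑siloxy‑1,3‑diene, erasing the enal geometry.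

Step 4
Reactants: 7 (S)-lactic acid; 8 pivalaldehyde
Product: 9 (2S,5S)-2-tert-butyl-5-methyl-1,3-dioxolan-4-one
Conditions: TsOH·H2O (cat.), H2SO4 (cat.), pentane, reflux, Dean–Stark; recrystallisation (Et2O/pentane, −78 °C)
Reagents that add atoms: none
Why: Acid‑catalysed acetalisation (self‑regeneration of stereocentres); the lactate centre is untouched, the cis acetal is favoured and is purified by crystallisation.

Step 5
Reactants: 9 (2S,5S)-2-tert-butyl-5-methyl-1,3-dioxolan-4-one
Product: 12 (2S,4S)-2-tert-butyl-4-methyl-5-oxo-1,3-dioxolane-4-carbonyl chloride, via lithium enolate 10 (not isolated), via lithium carboxylate 11 (not isolated)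
Conditions: LDA, THF, −78 °C; CO2 (g), −78 °C; evaporate volatiles; (COCl)2, DMF (cat.), CH2Cl2, 0 °C → rt
Reagents that add atoms: carbon dioxide, O=C=O; oxalyl chloride, ClC(=O)C(=O)Cl
Why: C‑carboxylation of the dioxolanone enolate anti to the tert‑butyl group puts the carboxyl where the lactate α‑hydrogen was, which fixes the future C7; the carboxylate is chlorinated under Vilsmeier‑type activation and, having no α‑hydrogen, cannot form a ketene.

Step 6
Reactants: 12 (2S,4S)-2-tert-butyl-4-methyl-5-oxo-1,3-dioxolane-4-carbonyl chloride; 6 tert-butyl(dimethyl){[(1E)-3-methylidenedodec-1-en-4-yn-1-yl]oxy}silane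
Product: 13 (2Z)-5-[(2S,4R)-2-tert-butyl-4-methyl-5-oxo-1,3-dioxolan-4-yl]-3-(non-1-yn-1-yl)-5-oxopent-2-enal
Conditions: ZnBr2 (10 mol %), CH2Cl2, −40 → 0 °C; aq. NaHCO3; chromatography on buffered silica
Reagents that add atoms: none
Why: Vinylogous Mukaiyama‑type acylation: the hindered acid chloride should attack the unhindered CH2 terminus of the siloxydiene, and chromatography removes any isomer from attack at the internal carbon (which would lead to the enantiomer) and any C4 epimer from step 5; no bond to the quaternary carbon is touched.

Step 7
Reactants: 13 (2Z)-5-[(2S,4R)-2-tert-butyl-4-methyl-5-oxo-1,3-dioxolan-4-yl]-3-(non-1-yn-1-yl)-5-oxopent-2-enal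
Product: 15 (7R)-3-heptyl-7-hydroxy-7-methyl-6H-isochromene-6,8(7H)-dione, via formyl dienone 14 (not isolated)
Conditions: LiHMDS (LiN(SiMe3)2, 1.05 equiv), THF, −78 °C → rt; then AcOH (1.5 equiv), AgOTf (AgOSO2CF3, 5 mol %), THF/CH2Cl2, rt
Reagents that add atoms: none
Why: Deprotonation at C5 gives a stabilised anion delocalised from O1 to O6 with carbanion character at C8a, and lithium bridging O6 and the lactone carbonyl activates C8. C8a then attacks C8 in a Dieckmann (Lacey–Dieckmann‑type) condensation, a 6‑(enolendo)‑exo‑trig closure; the expelled hemiacetal alkoxide loses pivalaldehyde, which makes the closure irreversible, and the tricarbonyl C8a–H is transferred to the C7 alkoxide. Closure through C5 would give a four‑membered ring and closure through oxygen an eight‑membered one, so only the carbocycle can form, and the delocalised anion can rotate about C4a–C8a so both alkene isomers of 13 converge. After acidification, silver activates the alkyne and the formyl oxygen adds to C3 in a 6‑endo‑dig closure, as in the cycloisomerisation of o‑alkynyl aryl aldehydes; loss of the C8 enol proton gives the neutral pyran. The 6‑endo mode is secured by polarisation of the alkyne through C4a=C5–C6=O and by the fact that the C8 oxygen cannot bridge to the alkyne. No bond to C7 is made or broken, so its configuration is that set in step 5, and the acetal centre is discarded with the pivalaldehyde. The base stage is run without metal or nucleophile so that the alkyne is not attacked before the carbocycle exists and the formyl group is not cleaved, which would symmetrise the ring. One operation converts an acyclic chain into both rings of the target core.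

Step 8
Reactants: 15 (7R)-3-heptyl-7-hydroxy-7-methyl-6H-isochromene-6,8(7H)-dione; 16 decanoyl chloride
Product: 17 (7R)-3-heptyl-7-methyl-6,8-dioxo-7,8-dihydro-6H-isochromen-7-yl decanoate
Conditions: Et3N, DMAP (cat.), CH2Cl2, 0 °C → rt
Reagents that add atoms: none
Why: DMAP‑catalysed acyl transfer to the tertiary alcohol, a standard final step for this ring system; only the O–H bond reacts, so C7 keeps its configuration, and tertiary amines do not open the pyran.

## Compound list

1 | (2E)-3-methylpent-2-en-4-yn-1-ol | C#C/C(C)=C/CO | starting material
2 | 1-iodoheptane | CCCCCCCI | starting material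
3 | dilithium salt of 1 (alkoxide acetylide) | [Li+].[Li+].[C-]#C/C(C)=C/C[O-] | intermediate (not isolated)
4 | (2E)-3-methyldodec-2-en-4-yn-1-ol | CCCCCCCC#C/C(C)=C/CO | intermediate
5 | (2E)-3-methyldodec-2-en-4-ynal | CCCCCCCC#C/C(C)=C/C=O | intermediate
6 | tert-butyl(dimethyl){[(1E)-3-methylidenedodec-1-en-4-yn-1-yl]oxy}silane | C=C(C#CCCCCCCC)/C=C/O[Si](C)(C)C(C)(C)C | intermediate
7 | (S)-lactic acid | C[C@H](O)C(=O)O | starting material
8 | pivalaldehyde (2,2-dimethylpropanal) | CC(C)(C)C=O | starting material
9 | (2S,5S)-2-tert-butyl-5-methyl-1,3-dioxolan-4-one | C[C@@H]1O[C@H](C(C)(C)C)OC1=O | intermediate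
10 | lithium (2S)-2-tert-butyl-5-methyl-1,3-dioxol-4-olate | CC1=C([O-])O[C@@H](C(C)(C)C)O1.[Li+] | intermediate (not isolated)
11 | lithium (2S,4R)-2-tert-butyl-4-methyl-5-oxo-1,3-dioxolane-4-carboxylate | C[C@]1(C(=O)[O-])O[C@H](C(C)(C)C)OC1=O.[Li+] | intermediate (not isolated)
12 | (2S,4S)-2-tert-butyl-4-methyl-5-oxo-1,3-dioxolane-4-carbonyl chloride | C[C@]1(C(=O)Cl)O[C@H](C(C)(C)C)OC1=O | intermediate
13 | (2Z)-5-[(2S,4R)-2-tert-butyl-4-methyl-5-oxo-1,3-dioxolan-4-yl]-3-(non-1-yn-1-yl)-5-oxopent-2-enal | C[C@]1(C(=O)C/C(C#CCCCCCCC)=C/C=O)O[C@H](C(C)(C)C)OC1=O | intermediate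
14 | (3S)-2,3-dihydroxy-3-methyl-6-(non-1-yn-1-yl)-4-oxocyclohexa-1,5-diene-1-carbaldehyde (enol form of the formyl dienone) | O[C@]1(C)C(=O)C=C(C#CCCCCCCC)C(C=O)=C1O | intermediate (not isolated)
15 | (7R)-3-heptyl-7-hydroxy-7-methyl-6H-isochromene-6,8(7H)-dione | O[C@]1(C)C(=O)C=C2C=C(CCCCCCC)OC=C2C1=O | intermediate
16 | decanoyl chloride | CCCCCCCCCC(=O)Cl | starting material
17 | (7R)-3-heptyl-7-methyl-6,8-dioxo-7,8-dihydro-6H-isochromen-7-yl decanoate | CCCCCCCCCC(=O)O[C@]1(C)C(=O)C=C2C=C(CCCCCCC)OC=C2C1=O | target

## Step count and risks

Total steps: 8. Longest linear sequence: 6 (steps 1, 2, 3, 6, 7, 8).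

**Step 7 (key step).** The stabilised anion may add too slowly to the hindered lactone carbonyl. On warming, self‑condensation through the free aldehyde or premature O‑cyclisation onto the alkyne could then overtake ring closure. Cleavage of the formyl group by an adventitious nucleophile would symmetrise the carbocycle and erase the configuration. Fallback, from 13 back to 15: condensation of 13 with pyrrolidine (toluene, 4 Å sieves) should give the pyrrolidine vinylogous amide F1, in which C1 is masked and C8a is an enamine carbon. Heating F1 with MgBr2·OEt2 in toluene should bring about a Stork‑type intramolecular enamine acylation at the lactone, with loss of pivalaldehyde, to give the cyclised enaminone F2. Aqueous AcOH with AgOTf should then hydrolyse the enamine and close the pyran to 15, the acid keeping the released amine protonated and away from C1.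

**Step 6.** Attack through the internal carbon of the siloxydiene would put the acid chloride carbon on C8a and lead, after cyclisation, to the enantiomer. The Lewis acid may also desilylate the diene or open the acetal. Fallback, from 5 back to 13: condensation of 5 with morpholine (K2CO3, toluene) should give the morpholine dienamine F3. Acylation of F3 with 12 (Et3N, CH2Cl2, −20 °C, no Lewis acid) should give the morpholino dienone F4, a stable vinylogous amide from which a regioisomer can be separated. Mild aqueous acid (AcOH, THF/H2O) should hydrolyse F4 to 13.

**Step 5.** Incomplete facial selectivity in the carboxylation would give the C4 epimer, which becomes the enantiomer after step 7. The carboxylate may decarboxylate, and residual amine may consume oxalyl chloride. Fallback, from 9 (through its enolate 10) back to 12: trapping the enolate with benzyl chloroformate should give the benzyl ester F5, a stable compound from which the minor diastereomer can be removed. Hydrogenolysis (H2, Pd/C, EtOAc) should give the free acid F6, and 1‑chloro‑N,N,2‑trimethylprop‑1‑en‑1‑amine under neutral conditions should convert F6 into 12.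

The enantiomeric purity of 17 rests on steps 5 and 6; both possible leaks give isomers of 13 that are separable (a diastereomer and a constitutional isomer), so purification at 13 protects it.

## Further compounds

F1 | step 7 | (2E,4E)-1-[(2S,4R)-2-tert-butyl-4-methyl-5-oxo-1,3-dioxolan-4-yl]-3-(non-1-yn-1-yl)-5-(pyrrolidin-1-yl)penta-2,4-dien-1-one | C[C@]1(C(=O)/C=C(C#CCCCCCCC)\C=C\N2CCCC2)O[C@H](C(C)(C)C)OC1=O
F2 | step 7 | (2R,4Z)-2-hydroxy-2-methyl-5-(non-1-yn-1-yl)-4-(pyrrolidin-1-ylmethylidene)cyclohex-5-ene-1,3-dione | O[C@]1(C)C(=O)C=C(C#CCCCCCCC)/C(=C/N2CCCC2)C1=O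
F3 | step 6 | 4-[(1E)-3-methylidenedodec-1-en-4-yn-1-yl]morpholine | C=C(C#CCCCCCCC)/C=C/N1CCOCC1
F4 | step 6 | (2E,4E)-1-[(2S,4R)-2-tert-butyl-4-methyl-5-oxo-1,3-dioxolan-4-yl]-5-(morpholin-4-yl)-3-(non-1-yn-1-yl)penta-2,4-dien-1-one | C[C@]1(C(=O)/C=C(C#CCCCCCCC)\C=C\N2CCOCC2)O[C@H](C(C)(C)C)OC1=O
F5 | step 5 | benzyl (2S,4R)-2-tert-butyl-4-methyl-5-oxo-1,3-dioxolane-4-carboxylate | C[C@]1(C(=O)OCc2ccccc2)O[C@H](C(C)(C)C)OC1=O
F6 | step 5 | (2S,4R)-2-tert-butyl-4-methyl-5-oxo-1,3-dioxolane-4-carboxylic acid | C[C@]1(C(=O)O)O[C@H](C(C)(C)C)OC1=O
A1 | alternative 1 | 2,4-dihydroxy-3-methyl-6-(non-1-yn-1-yl)benzaldehyde | O=Cc1c(O)c(C)c(O)cc1C#CCCCCCCC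
A2 | alternative 1 | 3-heptyl-8-hydroxy-7-methyl-6H-isochromen-6-one (neutral form of the 2-benzopyrylium) | CCCCCCCC1=CC2=CC(=O)C(C)=C(O)C2=CO1
A3 | alternative 2 | 2-heptyl-4-methylidene-4H-pyran | C=C1C=COC(CCCCCCC)=C1
A4 | alternative 2 | 2-(decanoyloxy)-2-methylpropanedioyl dichloride | CCCCCCCCCC(=O)OC(C)(C(=O)Cl)C(=O)Cl
A5 | alternative 3 | (2S,5R)-2-tert-butyl-5-methyl-5-[(2E)-3-methyldodec-2-en-4-ynoyl]-1,3-dioxolan-4-one | C[C@]1(C(=O)/C=C(C)/C#CCCCCCCC)O[C@H](C(C)(C)C)OC1=O
A6 | alternative 3 | 2-hydroxy-2-methyl-5-(non-1-yn-1-yl)cyclohex-4-ene-1,3-dione (configurationally labile, no descriptor) | CC1(O)C(=O)CC(C#CCCCCCCC)=CC1=O
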